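## Retrosynthetic overview

1. Cembrane numbering is used: C1 is the ring-fusion CH, C2 the lactone O–CH, C3=C4 and C7=C8 the E-alkenes, C11–C12 the oxirane (C12 quaternary, methyl C20), C13 the CH–OAc, C14 a CH2, and C15(=C17H2)–C16(=O) the lactone carbons.
2. Enabling feature: the C11–C12 oxirane inside the 14-membered ring. Its quaternary carbon C12 carries only a methyl group and sits next to the oxygenated stereocentre C13, so C12 can be a methyl ketone biased by C13; C11 is a CH next to a plain CH2, so it can be a sulfonium-ylide carbon.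
3. Key disconnection: the C11–C12 bond. An intramolecular sulfonium-ylide epoxidation of keto sulfonium salt 21 closes the 14-membered carbocycle and the oxirane together and sets C11 and C12; the ketone oxygen becomes the oxirane oxygen.
4. Salt 21 comes from cis-α-methylene lactone 18 by Wacker oxidation and triflate/Ph2S alkylation. Lactone 18 comes from a catalytic asymmetric chromium 2-(alkoxycarbonyl)allylation of enal 8 (from farnesyl acetate) with bromide 15 (from acrolein: allylboration sets C13, then cross-metathesis).
5. Ring order: five-membered lactone first (step 9, sets C1 and C2), then the 14-membered ring and the oxirane in one operation (step 12); desilylation and acetylation finish the synthesis.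

Key step: step 12

Remark 1: compounds 2–5 are racemic at the bromohydrin/epoxide carbon (C10 of the farnesyl chain); this centre is excised in step 3, so their SMILES leave it undefined.
Remark 2: in step 9 the antipode of the carbazole bis(oxazoline) ligand that directs the allylchromium reagent to the Re face of enal 8 is assumed; the sense has to be assigned on a model enal, and both antipodes are available from D- or L-valinol.

## Route

Step 1
Reactants: 1 (2E,6E)-farnesyl acetate
Product: 2 (2E,6E)-10-bromo-11-hydroxy-3,7,11-trimethyldodeca-2,6-dien-1-yl acetate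
Conditions: NBS, THF/H2O, 0 °C
Reagents that add atoms: N-bromosuccinimide, O=C1CCC(=O)N1Br; water, O
Why: Regioselective bromohydrin formation at the terminal trisubstituted alkene of the farnesyl chain in aqueous THF, with Markovnikov attack of water; the new centre is racemic and is excised in step 3.

Step 2
Reactants: 2 bromohydrin acetate
Product: 4 (2E,6E)-10,11-epoxy-3,7,11-trimethyldodeca-2,6-dien-1-ol, via epoxy acetate 3 (not isolated)
Conditions: K2CO3, MeOH, rt
Reagents that add atoms: none
Why: Intramolecular Williamson etherification of the bromohydrin closes the oxirane, and base-catalysed methanolysis removes the acetate in the same pot.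

Step 3
Reactants: 4 epoxy alcohol
Product: 6 (4E,8E)-10-hydroxy-4,8-dimethyldeca-4,8-dienal, via triol 5 (not isolated)
Conditions: H5IO6, THF/H2O, 0 °C
Reagents that add atoms: none
Why: Acidic hydrolysis of the trisubstituted epoxide (water attacks the tertiary carbon) followed by Malaprade glycol cleavage should release acetone and the C11 aldehyde, the trisubstituted alkenes and the allylic alcohol being inert to periodic acid at 0 °C.

Step 4
Reactants: 6 hydroxy aldehyde
Product: 7 (2E,6E)-3,7-dimethyldeca-2,6-diene-1,10-diol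
Conditions: NaBH4, MeOH, 0 °C
Reagents that add atoms: none
Why: Chemoselective borohydride reduction of the saturated aldehyde; no other reducible group is present.

Step 5
Reactants: 7 diol
Product: 8 (2E,6E)-10-hydroxy-3,7-dimethyldeca-2,6-dienal
Conditions: MnO2, CH2Cl2, rt
Reagents that add atoms: none
Why: MnO2 oxidises only the allylic alcohol (C2) and leaves the saturated primary alcohol (C11) and the E geometry untouched.

Step 6
Reactants: 9 acrolein; 10 (+)-B-allyldiisopinocampheylborane
Product: 12 (R)-hexa-1,5-dien-3-ol, via borinate ester 11 (not isolated)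
Conditions: Et2O, −78 °C; then NaOH, H2O2, 0 °C to rt
Reagents that add atoms: (+)-B-allyldiisopinocampheylborane, C=CCB([C@H]1C[C@H]2C[C@@H]([C@@H]1C)C2(C)C)[C@H]1C[C@H]2C[C@@H]([C@@H]1C)C2(C)C
Why: Brown allylboration through a chair Zimmerman–Traxler transition state; the isopinocampheyl groups derived from (−)-α-pinene should deliver the allyl group to the Re face of acrolein and so set the (R)-carbinol, the future C13.

Step 7
Reactants: 12 (R)-hexa-1,5-dien-3-ol
Product: 13 tert-butyl[(3R)-hexa-1,5-dien-3-yloxy]dimethylsilane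
Conditions: TBSCl, imidazole, DMF, rt
Reagents that add atoms: tert-butyldimethylsilyl chloride, CC(C)(C)[Si](C)(C)Cl
Why: Standard silylation of a secondary alcohol; the bulky, non-chelating silyl ether later serves as the Felkin–Anh control element.

Step 8
Reactants: 13 diene silyl ether; 14 methyl 2-(bromomethyl)acrylate
Product: 15 methyl (2Z,5R)-2-(bromomethyl)-5-(tert-butyldimethylsilyloxy)hepta-2,6-dienoate
Conditions: second-generation Hoveyda–Grubbs catalyst RuCl2(SIMes)(=CH-C6H4-2-O-i-Pr) (5 mol%), excess 14, CH2Cl2, 40 °C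
Reagents that add atoms: methyl 2-(bromomethyl)acrylate, C=C(CBr)C(=O)OC
Why: Olefin cross-metathesis at the unhindered homoallylic terminal alkene (the vinyl group next to the silyloxy-bearing carbon is sterically deactivated), under thermodynamic control that places the chain trans to the ester, which is the Z isomer by the CIP rules.

Step 9
Reactants: 8 hydroxy enal; 15 allylic bromide
Product: 18 (4S,5S)-4-[(2R)-2-(tert-butyldimethylsilyloxy)but-3-en-1-yl]-5-[(1E,5E)-9-hydroxy-2,6-dimethylnona-1,5-dien-1-yl]-3-methylideneoxolan-2-one, via allylchromium species 16 (not isolated), via bis-trimethylsilyl adduct 17 (not isolated)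
Conditions: CrCl2 (10 mol%), 1,8-bis(4-isopropyl-4,5-dihydrooxazol-2-yl)-3,6-diphenyl-9H-carbazole ligand (12 mol%), Mn powder, i-Pr2NEt, Me3SiCl, THF, rt; then PPTS, MeOH, rt
Reagents that add atoms: none
Why: Catalytic asymmetric Nozaki–Hiyama–Kishi-type 2-(alkoxycarbonyl)allylation: allylchromium species 16 (chain cis to CH2Cr) should add through its γ-carbon in a chair transition state to give the syn adduct and hence the cis lactone, the ligand directs attack to the Re face of the enal to set 2S and with it 1S, and desilylation in methanol lets the C2 hydroxyl lactonise onto the methyl ester.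

Step 10
Reactants: 18 vinyl lactone
Product: 19 (4S,5S)-4-[(2R)-2-(tert-butyldimethylsilyloxy)-3-oxobutyl]-5-[(1E,5E)-9-hydroxy-2,6-dimethylnona-1,5-dien-1-yl]-3-methylideneoxolan-2-one
Conditions: PdCl2[2-(4,5-dihydrooxazol-2-yl)quinoline] (5 mol%), AgSbF6 (12 mol%), aq. t-BuOOH, CH2Cl2, 0 °C to rt
Reagents that add atoms: tert-butyl hydroperoxide, CC(C)(C)OO
Why: Tsuji–Wacker oxidation with the quinoline–oxazoline palladium catalyst and t-BuOOH should convert the terminal alkene next to the protected carbinol into the methyl ketone with Markovnikov selectivity and without touching C13, while the trisubstituted alkenes and the electron-poor methylene lactone do not react.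

Step 11
Reactants: 19 hydroxy ketone
Product: 21 {(4E,8E)-9-[(2S,3S)-3-((2R)-2-(tert-butyldimethylsilyloxy)-3-oxobutyl)-4-methylidene-5-oxooxolan-2-yl]-4,8-dimethylnona-4,8-dien-1-yl}diphenylsulfonium trifluoromethanesulfonate, via primary triflate 20 (not isolated)
Conditions: Tf2O, 2,6-di-tert-butyl-4-methylpyridine, CH2Cl2, −78 °C; then Ph2S (excess), −78 °C to rt
Reagents that add atoms: trifluoromethanesulfonic anhydride, O=S(=O)(OS(=O)(=O)C(F)(F)F)C(F)(F)F; diphenyl sulfide, c1ccc(Sc2ccccc2)cc1
Why: Triflation of the only free hydroxyl at −78 °C with a hindered non-nucleophilic base, then SN2 displacement by diphenyl sulfide, should give the alkyldiphenylsulfonium salt whose only α-CH2 group is C11.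

Step 12
Reactants: 21 keto sulfonium triflate
Product: 24 (1S,2S,3E,7E,11R,12S,13R)-13-(tert-butyldimethylsilyloxy)-11,12-epoxycembra-3,7,15(17)-trien-16,2-olide, via sulfonium ylide 22 (not isolated), via betaine 23 (not isolated)
Conditions: LiN(SiMe3)2 (1.05 equiv, slow addition), THF (1 mM), −78 °C to −30 °C
Reagents that add atoms: none
Why: Proposed new method: LiN(SiMe3)2 should remove a proton from the only S-bound CH2 of 21 (far more acidic than the ketone and lactone α-hydrogens) to give the non-stabilised ylide 22, whose carbanion carbon C11 adds 1,2 to the C12 methyl ketone (14-exo-trig closure of the carbocycle) to give betaine 23, and the C12 alkoxide then expels diphenyl sulfide from C11 with inversion (3-exo-tet closure of the oxirane), so that the ketone oxygen becomes the epoxide oxygen. The closest known reaction type is the Corey–Chaykovsky epoxidation of ketones with alkyldiphenylsulfonium ylides, known intermolecularly and for intramolecular closure of five- to seven-membered rings but not for a macrocyclising closure. C12 is set by Felkin–Anh addition anti to the non-chelating C13 silyloxy group, which gives the required anti relationship of the C12 and C13 oxygens (12S from 13R). C11 is set in the irreversible addition, in which the C10 chain on the ylide carbon is placed away from the bulky C13 branch of the ketone and next to its methyl group, the arrangement that also corresponds to the less strained E-type 14-membered ring, so that after inversion the trans-oxirane (11R) should result. The step needs 1,2-addition to the ketone rather than conjugate addition to the lactone methylene C17 (which would close a 13-membered ring and a cyclopropane) or proton transfer; this rests on the kinetic preference of non-stabilised sulfonium ylides for C=O addition, on both closures being macrocyclic so that neither has an entropic advantage, and on high dilution at low temperature to suppress bimolecular pathways.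

Step 13
Reactants: 24 silyl ether
Product: 25 (1S,2S,3E,7E,11R,12R,13R)-11,12-epoxy-13-hydroxycembra-3,7,15(17)-trien-16,2-olide
Conditions: Bu4NF, AcOH (1:1), THF, 0 °C to rt
Reagents that add atoms: none
Why: Fluoride-mediated cleavage of the silyl ether; buffering with acetic acid keeps the C13 oxygen protonated and so should avoid Payne rearrangement and oxa-Michael addition to the methylene lactone (the C12 descriptor changes by the CIP rules only, not in space).

Step 14
Reactants: 25 epoxy alcohol
Product: 26 (1S,2S,3E,7E,11R,12S,13R)-13-acetoxy-11,12-epoxycembra-3,7,15(17)-trien-16,2-olide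
Conditions: Ac2O, pyridine, DMAP (cat.), CH2Cl2, 0 °C to rt
Reagents that add atoms: acetic anhydride, CC(=O)OC(C)=O
Why: DMAP-catalysed acylation of the secondary C13 alcohol, which does not touch any stereocentre.

## Compound list

1 | (2E,6E)-farnesyl acetate | CC(=O)OC/C=C(\C)CC/C=C(\C)CCC=C(C)C | starting material
2 | (2E,6E)-10-bromo-11-hydroxy-3,7,11-trimethyldodeca-2,6-dien-1-yl acetate (racemic at C10) | CC(=O)OC/C=C(\C)CC/C=C(\C)CCC(Br)C(C)(C)O | intermediate
3 | (2E,6E)-10,11-epoxy-3,7,11-trimethyldodeca-2,6-dien-1-yl acetate (racemic at C10) | CC(=O)OC/C=C(\C)CC/C=C(\C)CCC1OC1(C)C | intermediate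
4 | (2E,6E)-10,11-epoxy-3,7,11-trimethyldodeca-2,6-dien-1-ol (racemic at C10) | OC/C=C(\C)CC/C=C(\C)CCC1OC1(C)C | intermediate
5 | (2E,6E)-3,7,11-trimethyldodeca-2,6-diene-1,10,11-triol (racemic at C10) | OC/C=C(\C)CC/C=C(\C)CCC(O)C(C)(C)O | intermediate
6 | (4E,8E)-10-hydroxy-4,8-dimethyldeca-4,8-dienal | OC/C=C(\C)CC/C=C(\C)CCC=O | intermediate
7 | (2E,6E)-3,7-dimethyldeca-2,6-diene-1,10-diol | OC/C=C(\C)CC/C=C(\C)CCCO | intermediate
8 | (2E,6E)-10-hydroxy-3,7-dimethyldeca-2,6-dienal | O=C/C=C(\C)CC/C=C(\C)CCCO | intermediate
9 | acrolein | C=CC=O | starting material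
10 | (+)-B-allyldiisopinocampheylborane (isopinocampheyl groups from (−)-α-pinene) | C=CCB([C@H]1C[C@H]2C[C@@H]([C@@H]1C)C2(C)C)[C@H]1C[C@H]2C[C@@H]([C@@H]1C)C2(C)C | starting material
11 | (R)-hexa-1,5-dien-3-yl diisopinocampheylborinate | C=CC[C@@H](OB([C@H]1C[C@H]2C[C@@H]([C@@H]1C)C2(C)C)[C@H]1C[C@H]2C[C@@H]([C@@H]1C)C2(C)C)C=C | intermediate
12 | (R)-hexa-1,5-dien-3-ol | C=CC[C@@H](O)C=C | intermediate
13 | tert-butyl[(3R)-hexa-1,5-dien-3-yloxy]dimethylsilane | C=CC[C@@H](O[Si](C)(C)C(C)(C)C)C=C | intermediate
14 | methyl 2-(bromomethyl)acrylate | C=C(CBr)C(=O)OC | starting material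
15 | methyl (2Z,5R)-2-(bromomethyl)-5-(tert-butyldimethylsilyloxy)hepta-2,6-dienoate | COC(=O)/C(CBr)=C/C[C@@H](O[Si](C)(C)C(C)(C)C)C=C | intermediate
16 | allylchromium dichloride species from 15 (chain cis to CH2Cr; chiral ligand on chromium not drawn) | Cl[Cr](Cl)C/C(=C\C[C@@H](O[Si](C)(C)C(C)(C)C)C=C)C(=O)OC | intermediate
17 | methyl (3S,4S,5E,9E)-3-[(2R)-2-(tert-butyldimethylsilyloxy)but-3-en-1-yl]-6,10-dimethyl-2-methylidene-4,13-bis(trimethylsilyloxy)trideca-5,9-dienoate | C=C(C(=O)OC)[C@H](C[C@@H](O[Si](C)(C)C(C)(C)C)C=C)[C@@H](O[Si](C)(C)C)/C=C(\C)CC/C=C(\C)CCCO[Si](C)(C)C | intermediate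
18 | (4S,5S)-4-[(2R)-2-(tert-butyldimethylsilyloxy)but-3-en-1-yl]-5-[(1E,5E)-9-hydroxy-2,6-dimethylnona-1,5-dien-1-yl]-3-methylideneoxolan-2-one | C=C1C(=O)O[C@@H](/C=C(\C)CC/C=C(\C)CCCO)[C@H]1C[C@@H](O[Si](C)(C)C(C)(C)C)C=C | intermediate
19 | (4S,5S)-4-[(2R)-2-(tert-butyldimethylsilyloxy)-3-oxobutyl]-5-[(1E,5E)-9-hydroxy-2,6-dimethylnona-1,5-dien-1-yl]-3-methylideneoxolan-2-one | C=C1C(=O)O[C@@H](/C=C(\C)CC/C=C(\C)CCCO)[C@H]1C[C@@H](O[Si](C)(C)C(C)(C)C)C(C)=O | intermediate
20 | primary triflate of 19 (C11–OTf) | C=C1C(=O)O[C@@H](/C=C(\C)CC/C=C(\C)CCCOS(=O)(=O)C(F)(F)F)[C@H]1C[C@@H](O[Si](C)(C)C(C)(C)C)C(C)=O | intermediate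
21 | {(4E,8E)-9-[(2S,3S)-3-((2R)-2-(tert-butyldimethylsilyloxy)-3-oxobutyl)-4-methylidene-5-oxooxolan-2-yl]-4,8-dimethylnona-4,8-dien-1-yl}diphenylsulfonium trifluoromethanesulfonate | C=C1C(=O)O[C@@H](/C=C(\C)CC/C=C(\C)CCC[S+](c2ccccc2)c2ccccc2)[C@H]1C[C@@H](O[Si](C)(C)C(C)(C)C)C(C)=O.[O-]S(=O)(=O)C(F)(F)F | intermediate
22 | sulfonium ylide of 21 (carbanion at C11) | C=C1C(=O)O[C@@H](/C=C(\C)CC/C=C(\C)CC[CH-][S+](c2ccccc2)c2ccccc2)[C@H]1C[C@@H](O[Si](C)(C)C(C)(C)C)C(C)=O | intermediate
23 | macrocyclic betaine (C11–C12 bond formed; C11 bears S+Ph2, C12 bears O−; C1, C2, C12, C13 arranged as in 24, C11 as before inversion) | C=C1C(=O)O[C@H]2/C=C(\C)CC/C=C(\C)CC[C@H]([S+](c3ccccc3)c3ccccc3)[C@@]([O-])(C)[C@H](O[Si](C)(C)C(C)(C)C)C[C@@H]12 | intermediate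
24 | (1S,2S,3E,7E,11R,12S,13R)-13-(tert-butyldimethylsilyloxy)-11,12-epoxycembra-3,7,15(17)-trien-16,2-olide | C=C1C(=O)O[C@H]2/C=C(\C)CC/C=C(\C)CC[C@H]3O[C@]3(C)[C@H](O[Si](C)(C)C(C)(C)C)C[C@@H]12 | intermediate
25 | (1S,2S,3E,7E,11R,12R,13R)-11,12-epoxy-13-hydroxycembra-3,7,15(17)-trien-16,2-olide | C=C1C(=O)O[C@H]2/C=C(\C)CC/C=C(\C)CC[C@H]3O[C@]3(C)[C@H](O)C[C@@H]12 | intermediate
26 | (1S,2S,3E,7E,11R,12S,13R)-13-acetoxy-11,12-epoxycembra-3,7,15(17)-trien-16,2-olide (CNP0146076.4) | C=C1C(=O)O[C@H]2/C=C(\C)CC/C=C(\C)CC[C@H]3O[C@]3(C)[C@H](OC(C)=O)C[C@@H]12 | target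

## Step count and risks

Total step count: 14. Longest linear sequence: 11 steps (steps 1–5 and 9–14, from farnesyl acetate).

Steps most likely to fail:

1. Step 12 (proposed new method). The ylide may be diverted by conjugate addition to the methylene lactone, by proton transfer or by oligomerisation, or the addition may proceed with poor facial or cis/trans selectivity. The fallback uses known chemistry and keeps the same ring-closing bond. It sets out from ketone 19: Dess–Martin oxidation of the primary alcohol should give keto aldehyde F1; double methylenation of aldehyde and ketone with Zn/CH2Br2/TiCl4 (non-basic, tolerant of the lactone) should give diene F2; ring-closing metathesis with the second-generation Hoveyda–Grubbs catalyst under high dilution should close the 14-membered ring as the (11E)-alkene F3, the electron-poor methylene lactone being a poor metathesis partner; buffered desilylation (Bu4NF/AcOH) should give allylic alcohol F4; hydroxyl-directed epoxidation with VO(acac)2/t-BuOOH, erythro-selective for a 2-methyl allylic alcohol because of allylic 1,2-strain, should then deliver epoxy alcohol 25, where the fallback comes back to the route.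

2. Step 9. Facial control may erode (mismatch between the ligand and the C13 centre of the bromide, or uncatalysed background allylation), or syn selectivity may be lost. The fallback sets out from 8 and 15: an indium-mediated Barbier allylation (In powder, THF/H2O, rt, then PPTS) tolerates the free hydroxyl, needs no silylation and is syn-selective through a closed transition state. Without reagent control it should give both cis lactones, 18 and its (4R,5R)-diastereomer F5; these are diastereomers because of the fixed C13 centre and would be separated by chromatography. The fallback comes back to the route at 18.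

3. Step 8. Cross-metathesis of the electron-poor 1,1-disubstituted acrylate may be slow, the diene 13 may homodimerise, or the alkene geometry may erode. The fallback sets out from 13: Lemieux–Johnson cleavage (OsO4 cat., NaIO4, 2,6-lutidine) of the unhindered, more electron-rich terminal alkene should give (3R)-3-(tert-butyldimethylsilyloxy)pent-4-enal F6; a Morita–Baylis–Hillman reaction with methyl acrylate (DABCO) should give adduct F7 as an epimer mixture at the new carbinol, which is of no consequence; bromination with allylic transposition (NBS, Me2S) should give the (Z)-bromide 15, where the fallback comes back to the route.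

Further compounds

F1 | step 12 | (4S,5S)-4-[(2R)-2-(tert-butyldimethylsilyloxy)-3-oxobutyl]-5-[(1E,5E)-2,6-dimethyl-9-oxonona-1,5-dien-1-yl]-3-methylideneoxolan-2-one | C=C1C(=O)O[C@@H](/C=C(\C)CC/C=C(\C)CCC=O)[C@H]1C[C@@H](O[Si](C)(C)C(C)(C)C)C(C)=O
F2 | step 12 | (4S,5S)-4-[(2R)-2-(tert-butyldimethylsilyloxy)-3-methylbut-3-en-1-yl]-5-[(1E,5E)-2,6-dimethyldeca-1,5,9-trien-1-yl]-3-methylideneoxolan-2-one | C=C1C(=O)O[C@@H](/C=C(\C)CC/C=C(\C)CCC=C)[C@H]1C[C@@H](O[Si](C)(C)C(C)(C)C)C(C)=C
F3 | step 12 | (1S,2S,3E,7E,11E,13R)-13-(tert-butyldimethylsilyloxy)cembra-3,7,11,15(17)-tetraen-16,2-olide | C=C1C(=O)O[C@H]2/C=C(\C)CC/C=C(\C)CC/C=C(\C)[C@H](O[Si](C)(C)C(C)(C)C)C[C@@H]12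
F4 | step 12 | (1S,2S,3E,7E,11E,13R)-13-hydroxycembra-3,7,11,15(17)-tetraen-16,2-olide | C=C1C(=O)O[C@H]2/C=C(\C)CC/C=C(\C)CC/C=C(\C)[C@H](O)C[C@@H]12
F5 | step 9 | (4R,5R)-4-[(2R)-2-(tert-butyldimethylsilyloxy)but-3-en-1-yl]-5-[(1E,5E)-9-hydroxy-2,6-dimethylnona-1,5-dien-1-yl]-3-methylideneoxolan-2-one | C=C1C(=O)O[C@H](/C=C(\C)CC/C=C(\C)CCCO)[C@@H]1C[C@@H](O[Si](C)(C)C(C)(C)C)C=C
F6 | step 8 | (3R)-3-(tert-butyldimethylsilyloxy)pent-4-enal | O=CC[C@@H](O[Si](C)(C)C(C)(C)C)C=C
F7 | step 8 | methyl (5R)-5-(tert-butyldimethylsilyloxy)-3-hydroxy-2-methylidenehept-6-enoate (epimer mixture at C3) | C=C(C(=O)OC)C(O)C[C@@H](O[Si](C)(C)C(C)(C)C)C=C
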